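**Strategy.** The dihydropyranone ring is disconnected at O1–C8a and C2–C3 (chromene numbering of the target), giving acetaldehyde and a propanoyl group on the methoxy-bearing vinylogous ester of the non-aromatic carbocycle. The key step exploits exactly this feature, MeO–C8a=C4a–C4=O next to the quaternary sp3 carbon C8: a chiral (acyloxy)borane-catalysed Mukaiyama aldol addition of the silyl dienol ether to acetaldehyde forms C2–C3 and both methyl-bearing stereocentres, and acid then closes the ring by addition–elimination at C8a, forming O1–C8a. The precursor is built from phloroglucinol by organocatalytic Friedel–Crafts alkylation, copper-catalysed allylic alkylation and palladium-catalysed dearomative prenylation; the carboxyl group stays masked as a cyclic acetal until the end.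

Key step: step 12

Remark: the acetal carbon C-2 of intermediates 3–17 is carried as a mixture of epimers (it is not a stereocentre of the target and is removed in step 13); the catalyst enantiomers named for steps 6, 9 and 12 are those expected from the accepted models, the antipodes being equally available.

Ring A is the dihydropyranone ring, ring B the carbocycle. Intermediates 4–14 are numbered as chromenes (O1, C2 acetal carbon, C4 propyl-bearing carbon).

**Step 1**
Reactants: 1 phloroglucinol; 2 (E)-hex-2-enal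
Product: 4 (4S)-2-methoxy-4-propyl-3,4-dihydro-2H-chromene-5,7-diol as C-2 epimers, via lactol 3 (not isolated)
Conditions: 1 (3 equiv), (R)-α,α-diphenylprolinol trimethylsilyl ether (20 mol%), PhCO2H (20 mol%), MeCN, 0 °C to rt; aqueous wash; then MeOH, PPTS (10 mol%), rt
Reagents that add atoms: methanol, CO
Why: Iminium-catalysed Friedel–Crafts conjugate addition of the phenol to the enal, hemiacetal closure onto an ortho hydroxyl and acid-catalysed acetalisation should work because all ring positions of 1 are equivalent, and the bulky group of the (R)-catalyst shields one face of the (E)-iminium ion so that the aryl group adds to the open face and sets the (4S) centre.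

**Step 2**
Reactants: 4 (4S)-2-methoxy-4-propyl-3,4-dihydro-2H-chromene-5,7-diol
Product: 5 (4S)-2-methoxy-4-propyl-5,7-bis{[2-(trimethylsilyl)ethoxy]methoxy}-3,4-dihydro-2H-chromene
Conditions: NaH (2.3 equiv), SEMCl (2.3 equiv), DMF, 0 °C to rt
Reagents that add atoms: 2-(trimethylsilyl)ethoxymethyl chloride, C[Si](C)(C)CCOCCl
Why: Williamson etherification of both phenols gives SEM ethers, which direct ortho-lithiation later and are removable with fluoride without acid.

**Step 3**
Reactants: 5 bis-SEM ether
Product: 6 (4S)-2-methoxy-6-(3-methylbut-2-en-1-yl)-4-propyl-5,7-bis{[2-(trimethylsilyl)ethoxy]methoxy}-3,4-dihydro-2H-chromene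
Conditions: n-BuLi (1.2 equiv), THF, 0 °C; CuBr·SMe2 (10 mol%), prenyl bromide, −78 °C to 0 °C
Reagents that add atoms: prenyl bromide, CC(C)=CCBr
Why: Directed ortho-metalation should occur at C-6, the position flanked by both SEM-oxy groups, and the copper-assisted aryl nucleophile is alkylated by prenyl bromide at its primary carbon (SN2).

**Step 4**
Reactants: 6 C-6 prenyl arene
Product: 7 (2E)-4-[(4S)-2-methoxy-4-propyl-5,7-bis{[2-(trimethylsilyl)ethoxy]methoxy}-3,4-dihydro-2H-chromen-6-yl]-2-methylbut-2-en-1-ol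
Conditions: SeO2 (0.3 equiv), t-BuOOH (3 equiv), CH2Cl2, 0 °C to rt
Reagents that add atoms: tert-butyl hydroperoxide, CC(C)(C)OO
Why: Sharpless SeO2/t-BuOOH allylic oxidation (ene reaction, then [2,3]-sigmatropic shift) oxidises the methyl group trans to the chain of the trisubstituted alkene and should give the (E)-allylic alcohol only.

**Step 5**
Reactants: 7 (E)-allylic alcohol
Product: 8 (4S)-6-[(2E)-4-chloro-3-methylbut-2-en-1-yl]-2-methoxy-4-propyl-5,7-bis{[2-(trimethylsilyl)ethoxy]methoxy}-3,4-dihydro-2H-chromene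
Conditions: NCS, Me2S, CH2Cl2, −20 °C to 0 °C
Reagents that add atoms: N-chlorosuccinimide, O=C1CCC(=O)N1Cl
Why: Corey–Kim chlorination through the alkoxysulfonium salt replaces the primary allylic hydroxyl by chloride (SN2) without allylic transposition or loss of the (E) geometry.

**Step 6**
Reactants: 8 (E)-allylic chloride
Product: 9 (4S)-2-methoxy-6-[(2R)-5-methyl-2-(prop-1-en-2-yl)hex-5-en-1-yl]-4-propyl-5,7-bis{[2-(trimethylsilyl)ethoxy]methoxy}-3,4-dihydro-2H-chromene
Conditions: 3-methylbut-3-enylmagnesium bromide (1.3 equiv, from 4-bromo-2-methylbut-1-ene and Mg in Et2O), copper thiophene-2-carboxylate Cu(O2CC4H3S) (3 mol%), (S,S,S)-2,2′-binaphthol-derived phosphoramidite of bis[1-(2-methoxyphenyl)ethyl]amine (3.3 mol%), CH2Cl2, −78 °C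
Reagents that add atoms: 4-bromo-2-methylbut-1-ene (used as its Grignard reagent), C=C(C)CCBr
Why: Copper-catalysed asymmetric allylic alkylation of a 2-methyl-substituted allylic chloride with a Grignard reagent should deliver the alkyl group to the γ-carbon (SN2′), creating the isopropenyl group and the new centre in one event, with the phosphoramidite ligand selecting the alkene face to give (R).

**Step 7**
Reactants: 9 side-chain arene
Product: 10 1-[(4S)-2-methoxy-6-[(2R)-5-methyl-2-(prop-1-en-2-yl)hex-5-en-1-yl]-4-propyl-5,7-bis{[2-(trimethylsilyl)ethoxy]methoxy}-3,4-dihydro-2H-chromen-8-yl]propan-1-one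
Conditions: n-BuLi (1.3 equiv), TMEDA, THF, −78 °C to −20 °C; N-methoxy-N-methylpropanamide, −78 °C to 0 °C
Reagents that add atoms: N-methoxy-N-methylpropanamide, CCC(=O)N(C)OC
Why: The only aromatic hydrogen left (C-8, between a SEM-oxy group and the ring oxygen) is removed by directed ortho-metalation, and the aryllithium is acylated by the Weinreb amide, whose chelated adduct prevents over-addition.

**Step 8**
Reactants: 10 aryl ethyl ketone
Product: 11 1-[(4S)-5,7-dihydroxy-2-methoxy-6-[(2R)-5-methyl-2-(prop-1-en-2-yl)hex-5-en-1-yl]-4-propyl-3,4-dihydro-2H-chromen-8-yl]propan-1-one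
Conditions: TBAF (6 equiv), THF/DMPU, 60 °C; NH4Cl work-up
Reagents that add atoms: none
Why: Fluoride attacks silicon and each SEM group fragments to Me3SiF, ethene and formaldehyde under basic conditions that should leave the methyl acetal, the ketone and the alkenes untouched.

**Step 9**
Reactants: 11 diphenol
Product: 12 (4S,6R)-7-hydroxy-2-methoxy-6-(3-methylbut-2-en-1-yl)-6-[(2R)-5-methyl-2-(prop-1-en-2-yl)hex-5-en-1-yl]-8-propanoyl-4-propyl-3,4-dihydro-2H-chromen-5(6H)-one
Conditions: Pd2(dba)3 (2.5 mol%), (1R,2R)-N,N′-bis[2-(diphenylphosphanyl)benzoyl]cyclohexane-1,2-diamine (7.5 mol%), prenyl acetate (1.2 equiv), Cs2CO3 (1.1 equiv), THF, 0 °C to rt; NaH2PO4 work-up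
Reagents that add atoms: prenyl acetate, CC(C)=CCOC(C)=O
Why: In this Tsuji–Trost allylic alkylation with dearomatisation, the phenoxide should attack the π-prenyl palladium complex through C-6 (the carbon flanked by both oxygens) at the unsubstituted allyl terminus to give a stable vinylogous acid, and the chiral diphosphine differentiates the two faces of the planar nucleophile to set the quaternary centre as (R), the existing centres being remote.

**Step 10**
Reactants: 12 dearomatised enol
Product: 13 (4S,6R)-2,7-dimethoxy-6-(3-methylbut-2-en-1-yl)-6-[(2R)-5-methyl-2-(prop-1-en-2-yl)hex-5-en-1-yl]-8-propanoyl-4-propyl-3,4-dihydro-2H-chromen-5(6H)-one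
Conditions: TMSCHN2 (1.5 equiv), toluene/MeOH 4:1, 0 °C
Reagents that add atoms: (trimethylsilyl)diazomethane, C[Si](C)(C)C=[N+]=[N-]
Why: Diazoalkane O-methylation of the only acidic hydroxyl (the ring enol hydrogen-bonded to the propanoyl carbonyl) should give the methyl vinylogous ester whose methoxy group is the leaving group of the key step.

**Step 11**
Reactants: 13 methyl vinylogous ester
Product: 14 (4S,6R)-2,7-dimethoxy-6-(3-methylbut-2-en-1-yl)-6-[(2R)-5-methyl-2-(prop-1-en-2-yl)hex-5-en-1-yl]-4-propyl-8-[(1Z)-1-(trimethylsilyloxy)prop-1-en-1-yl]-3,4-dihydro-2H-chromen-5(6H)-one (used crude)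
Conditions: TMSOTf (1.3 equiv), Et3N (2.5 equiv), Et2O, −78 °C to 0 °C
Reagents that add atoms: trimethylsilyl trifluoromethanesulfonate, C[Si](C)(C)OS(=O)(=O)C(F)(F)F
Why: Soft enolisation (silyl triflate and amine) of the only enolisable carbonyl should give the silyl dienol ether, expected as the (Z) isomer because the methyl group avoids the ring substituents, while the amine buffers the acetal against the silyl triflate.

**Step 12**
Reactants: 14 silyl dienol ether; 15 acetaldehyde
Product: 17 ring-A-closed methyl acetal (2R,3S)-cis, via aldol silyl ether 16 (not isolated)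
Conditions: CH3CHO (3 equiv), (acyloxy)borane made in situ from (2S,3S)-2-O-(2,6-diisopropoxybenzoyl)tartaric acid and BH3·THF (20 mol%), EtCN, −78 °C; then CSA (0.2 equiv), MeOH, 0 °C to rt
Reagents that add atoms: none
Why: The (acyloxy)borane binds acetaldehyde and the (Z)-silyl dienol ether adds through an open transition state (Mukaiyama aldol), which forms C2–C3 and returns the methoxy vinylogous ester as the silyl-protected aldol 16; camphorsulfonic acid in methanol then frees the hydroxyl, which adds to C8a and expels methanol, forming O1–C8a (target numbering). The closest known reaction type is the Lewis-acid-catalysed cyclocondensation of 1-methoxy-3-silyloxy-1,3-dienes with aldehydes in its stepwise aldol–cyclisation form, for which tartrate-derived (acyloxy)boranes are known to give cis-2,3-disubstituted dihydropyran-4-ones. Ring A closes in the 6-endo-trig mode (conjugate addition to the enone carbon C8a, then elimination), which is open only because ring B is not aromatic, so that C8a is a vinylogous ester carbon. C2 and C3 are both set in the aldol event: the catalyst gives the syn adduct irrespective of enol ether geometry (cis ring after closure), and its (2S,3S)-tartrate backbone should expose the Si face of acetaldehyde, giving (2R,3S), the older centres being too far away to compete. The step needs ring closure at C8a and not at C5, secured because only C8a bears a leaving group conjugated to the side-chain carbonyl while the C5 oxygen is tied up in the acetal ring; it also needs the kinetic cis isomer to persist, which the base-free closure allows.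

**Step 13**
Reactants: 17 ring-A-closed methyl acetal
Product: 19 CNP0294320.1 (target acid), via aldehyde 18 (not isolated)
Conditions: 0.5 M HCl, THF/H2O, 0 °C to rt; then NaH2PO4, 2-methyl-2-butene (30 equiv), NaClO2, t-BuOH/H2O, 0 °C to rt
Reagents that add atoms: water, O; sodium chlorite, [Na+].[O-]Cl=O
Why: Dilute acid hydrolyses the enol-type cyclic acetal to the aldehyde and the free C5 enol, and Pinnick oxidation (chlorous acid, hypochlorite scavenged by 2-methyl-2-butene) converts the aldehyde into the acid without base, so the cis-2,3-dimethyl ring and the alkenes should survive.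

**Compound list**

1 | phloroglucinol (benzene-1,3,5-triol) | Oc1cc(O)cc(O)c1 | starting material
2 | (E)-hex-2-enal | CCC/C=C/C=O | starting material
3 | (4S)-4-propyl-3,4-dihydro-2H-chromene-2,5,7-triol (lactol, C-2 epimers) | OC1C[C@H](CCC)c2c(O)cc(O)cc2O1 | intermediate
4 | (4S)-2-methoxy-4-propyl-3,4-dihydro-2H-chromene-5,7-diol (C-2 epimers) | COC1C[C@H](CCC)c2c(O)cc(O)cc2O1 | intermediate
5 | (4S)-2-methoxy-4-propyl-5,7-bis{[2-(trimethylsilyl)ethoxy]methoxy}-3,4-dihydro-2H-chromene | COC1C[C@H](CCC)c2c(OCOCC[Si](C)(C)C)cc(OCOCC[Si](C)(C)C)cc2O1 | intermediate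
6 | 6-(3-methylbut-2-en-1-yl) derivative of 5 | COC1C[C@H](CCC)c2c(OCOCC[Si](C)(C)C)c(CC=C(C)C)c(OCOCC[Si](C)(C)C)cc2O1 | intermediate
7 | 6-[(2E)-4-hydroxy-3-methylbut-2-en-1-yl] derivative of 5 | COC1C[C@H](CCC)c2c(OCOCC[Si](C)(C)C)c(C/C=C(\C)CO)c(OCOCC[Si](C)(C)C)cc2O1 | intermediate
8 | 6-[(2E)-4-chloro-3-methylbut-2-en-1-yl] derivative of 5 | COC1C[C@H](CCC)c2c(OCOCC[Si](C)(C)C)c(C/C=C(\C)CCl)c(OCOCC[Si](C)(C)C)cc2O1 | intermediate
9 | 6-[(2R)-5-methyl-2-(prop-1-en-2-yl)hex-5-en-1-yl] derivative of 5 | COC1C[C@H](CCC)c2c(OCOCC[Si](C)(C)C)c(C[C@@H](CCC(C)=C)C(C)=C)c(OCOCC[Si](C)(C)C)cc2O1 | intermediate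
10 | 8-propanoyl derivative of 9 | COC1C[C@H](CCC)c2c(OCOCC[Si](C)(C)C)c(C[C@@H](CCC(C)=C)C(C)=C)c(OCOCC[Si](C)(C)C)c(C(=O)CC)c2O1 | intermediate
11 | 1-[(4S)-5,7-dihydroxy-2-methoxy-6-[(2R)-5-methyl-2-(prop-1-en-2-yl)hex-5-en-1-yl]-4-propyl-3,4-dihydro-2H-chromen-8-yl]propan-1-one | COC1C[C@H](CCC)c2c(O)c(C[C@@H](CCC(C)=C)C(C)=C)c(O)c(C(=O)CC)c2O1 | intermediate
12 | (4S,6R)-7-hydroxy-2-methoxy-6-(3-methylbut-2-en-1-yl)-6-[(2R)-5-methyl-2-(prop-1-en-2-yl)hex-5-en-1-yl]-8-propanoyl-4-propyl-3,4-dihydro-2H-chromen-5(6H)-one | C=C(C)CC[C@H](C[C@@]1(CC=C(C)C)C(=O)C2=C(OC(OC)C[C@@H]2CCC)C(C(=O)CC)=C1O)C(=C)C | intermediate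
13 | 7-O-methyl ether of 12 (2,7-dimethoxy compound) | C=C(C)CC[C@H](C[C@@]1(CC=C(C)C)C(=O)C2=C(OC(OC)C[C@@H]2CCC)C(C(=O)CC)=C1OC)C(=C)C | intermediate
14 | (Z)-trimethylsilyl enol ether of the propanoyl group of 13 | C=C(C)CC[C@H](C[C@@]1(CC=C(C)C)C(=O)C2=C(OC(OC)C[C@@H]2CCC)C(/C(O[Si](C)(C)C)=C/C)=C1OC)C(=C)C | intermediate
15 | acetaldehyde | CC=O | starting material
16 | 13 in which the propanoyl group is (2S,3R)-2-methyl-3-(trimethylsilyloxy)butanoyl | C=C(C)CC[C@H](C[C@@]1(CC=C(C)C)C(=O)C2=C(OC(OC)C[C@@H]2CCC)C(C(=O)[C@@H](C)[C@@H](C)O[Si](C)(C)C)=C1OC)C(=C)C | intermediate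
17 | target skeleton with ring A closed, (2R,3S)-cis; carboxyl carbon still a CH(OMe) acetal carbon bonded to the C5 oxygen (six-membered cyclic acetal) | C=C(C)CC[C@H](C[C@@]1(CC=C(C)C)C(=O)C2=C(OC(OC)C[C@@H]2CCC)C3=C1O[C@H](C)[C@H](C)C3=O)C(=C)C | intermediate
18 | (3S)-3-[(2R,3S,8R)-5-hydroxy-2,3-dimethyl-8-(3-methylbut-2-en-1-yl)-8-[(2R)-5-methyl-2-(prop-1-en-2-yl)hex-5-en-1-yl]-4,7-dioxo-2,3,7,8-tetrahydro-4H-chromen-6-yl]hexanal | C=C(C)CC[C@H](C[C@@]1(CC=C(C)C)C(=O)C([C@@H](CCC)CC=O)=C(O)C2=C1O[C@H](C)[C@H](C)C2=O)C(=C)C | intermediate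
19 | CNP0294320.1, (3S)-3-[(2R,3S,8R)-5-hydroxy-2,3-dimethyl-8-(3-methylbut-2-en-1-yl)-8-[(2R)-5-methyl-2-(prop-1-en-2-yl)hex-5-en-1-yl]-4,7-dioxo-2,3,7,8-tetrahydro-4H-chromen-6-yl]hexanoic acid | C=C(C)CC[C@H](C[C@@]1(CC=C(C)C)C(=O)C([C@@H](CCC)CC(=O)O)=C(O)C2=C1O[C@H](C)[C@H](C)C2=O)C(=C)C | target

**Totals.** Total step count: 13. Longest linear sequence: 13 steps (from phloroglucinol).

**Steps most likely to fail**

1. Step 12. The hindered, cross-conjugated silyl dienol ether may add too slowly, or with poor syn and facial selectivity, to a small enolisable aldehyde. The boron Lewis acid may also ionise the acetal, and the cis ring may epimerise during closure. Fallback, from 13 back to 17: ketone 13 is enolised with diisopinocampheylboron triflate (the enantiomer that attacks the Si face of acetaldehyde) and i-Pr2NEt in CH2Cl2 at −78 °C. Acetaldehyde is added and the boron aldolate is worked up with H2O2 in pH 7 buffer. The closed chair transition state of the (Z)-boron enolate (Paterson aldol) should give the syn-β-hydroxy ketone F1. CSA in MeOH then closes ring A with loss of methanol to give 17.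

2. Step 9. The phenoxide may be allylated on oxygen, at C-4a or through the branched allyl terminus, and facial selectivity at C-6 may be poor because the two flanking groups differ little. Fallback, from 11 back to 12: ion-pair control in place of the palladium complex. 11 is alkylated with prenyl bromide and CsOH·H2O under phase-transfer catalysis with N-(9-anthracenylmethyl)cinchoninium or -cinchonidinium bromide (10 mol%), whichever pseudoenantiomer leads to the (6R) centre, in toluene/CH2Cl2 at −40 °C. The C-6 epimers are diastereomers and can be separated if selectivity is incomplete. New compounds: none F0.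

3. Step 6. Direct SN2 substitution may compete with SN2′, and the ortho SEM-oxy groups may erode the enantioselectivity. Fallback, from 5 back to 9, with an auxiliary in place of the catalyst:
 - 5 is lithiated at C-6 (n-BuLi, THF, 0 °C) and formylated with DMF to the aldehyde F2.
 - NaBH4 gives the benzylic alcohol F3, and CBr4/PPh3 gives the benzylic bromide F4, which is used at once.
 - (R)-4-Benzyl-3-(3-methylbut-2-enoyl)oxazolidin-2-one F5 is made from (R)-4-benzyloxazolidin-2-one, n-BuLi and 3-methylbut-2-enoyl chloride.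
 - Its sodium dienolate (NaHMDS, THF, −78 °C) is alkylated by F4 at the α-carbon, on the face away from the benzyl group (Evans deconjugative alkylation), to give the imide F6 with the (R) centre and the isopropenyl group.
 - LiBH4 removes the auxiliary to give the primary alcohol F7, and Tf2O/2,6-lutidine gives the triflate F8.
 - Coupling with 2-methylallylmagnesium chloride (CuI 10 mol%, THF, −40 °C) returns 9.

**Further compounds**

F1 | step 12 | 13 in which the propanoyl group is (2S,3R)-3-hydroxy-2-methylbutanoyl | C=C(C)CC[C@H](C[C@@]1(CC=C(C)C)C(=O)C2=C(OC(OC)C[C@@H]2CCC)C(C(=O)[C@@H](C)[C@@H](C)O)=C1OC)C(=C)C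
F0 | step 9 | none | none
F2 | step 6 | (4S)-2-methoxy-4-propyl-5,7-bis{[2-(trimethylsilyl)ethoxy]methoxy}-3,4-dihydro-2H-chromene-6-carbaldehyde | COC1C[C@H](CCC)c2c(OCOCC[Si](C)(C)C)c(C=O)c(OCOCC[Si](C)(C)C)cc2O1
F3 | step 6 | 6-(hydroxymethyl) derivative of 5 | COC1C[C@H](CCC)c2c(OCOCC[Si](C)(C)C)c(CO)c(OCOCC[Si](C)(C)C)cc2O1
F4 | step 6 | 6-(bromomethyl) derivative of 5 | COC1C[C@H](CCC)c2c(OCOCC[Si](C)(C)C)c(CBr)c(OCOCC[Si](C)(C)C)cc2O1
F5 | step 6 | (R)-4-benzyl-3-(3-methylbut-2-enoyl)oxazolidin-2-one | CC(C)=CC(=O)N1[C@H](Cc2ccccc2)COC1=O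
F6 | step 6 | (R)-4-benzyl-3-[(2R)-2-(aryl-methyl)-3-methylbut-3-enoyl]oxazolidin-2-one, aryl = C-6 of 5 | COC1C[C@H](CCC)c2c(OCOCC[Si](C)(C)C)c(C[C@H](C(C)=C)C(=O)N3[C@H](Cc4ccccc4)COC3=O)c(OCOCC[Si](C)(C)C)cc2O1
F7 | step 6 | (2R)-2-(aryl-methyl)-3-methylbut-3-en-1-ol, aryl = C-6 of 5 | COC1C[C@H](CCC)c2c(OCOCC[Si](C)(C)C)c(C[C@H](C(C)=C)CO)c(OCOCC[Si](C)(C)C)cc2O1
F8 | step 6 | trifluoromethanesulfonate of F7 | COC1C[C@H](CCC)c2c(OCOCC[Si](C)(C)C)c(C[C@H](C(C)=C)COS(=O)(=O)C(F)(F)F)c(OCOCC[Si](C)(C)C)cc2O1
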